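## Analysis of the target

Guidongnin is a 6,7-seco-ent-kaurane; ent-kaurane numbering is used for every compound below. Cyclohexane ring A (C1–C5, C10) is cis-fused across C4–C5 to a γ-lactone (C19–O–C6). C10 is the spiro atom to a δ-lactone (ring B: C10–C20–O–C7–C8–C9), and C8–C9 is shared with a bicyclo[3.2.1]octane (ring C: C8, C9, C11–C14; ring D: C8, C14, C13, C16, C15). The bicycle carries the C16=C17 methylene, an allylic alcohol at C15 and an alcohol at C11.

There are eight stereocentres (C4, C5, C8, C9, C10, C11, C13, C15), three of them quaternary (C4, C8, C10). They form two contiguous triads, C4–C5–C10 and C10–C9–C8, that meet at the spiro carbon.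

On ring A the three oxidised one-carbon arms C19, C6 and C20 share one face; the C18 methyl, H5 and C9 lie on the other. On ring B, H9 and C15 lie on the side of C5, while C11, C14 and C1 lie on the other, so ring C is cis-fused to the δ-lactone in the structure as drawn. The C11 hydroxyl is equatorial on ring C, cis to C10 and turned away from the C15–C16 bridge. The C15 hydroxyl points from that bridge toward C9 and C11.

The sensitive groups are the two lactones and the 15-hydroxy-16-ene unit. C20–O sits cis to the C6 carbonyl on the neighbouring carbon, so a free C20 alkoxide can take the γ-lactone over from O19. Any C11 ketone on the way makes H9 formally enolisable.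

The difficulty lies in the spiro quaternary C10, wedged between C5 (itself next to quaternary C4) and C9, in the quaternary bridgehead C8, and in placing oxygen at C11 and C15 on a compact cage.

The strategy rests on one feature. C5 is α to the lactone carbonyl C6, and C10 is α to C20 once C20 is raised to the carboxyl level. C6–C5–C10–C20 is then a 1,4-dicarbonyl, and the ring-A bond C5–C10 joins two enolate carbons of like polarity.

## Retrosynthetic reasoning

**C11 and C15 carbinols.** Guidongnin 40 is traced to the 11,15-dione 39 by cutting two C–H bonds. Hydride is expected to reach C15 from the open face and so place the hydroxyl toward C9/C11, which allylic oxidation would not do. Dione 39 comes from ketone 37 through allylic oxidation at C15 (38).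

**Ring D.** In 37 the bond C13–C16 is cut. A vinyl radical at C16, made from the terminal alkyne on C15, adds to the β-carbon C13 of enone 35. This closes the five-membered ring, leaves the exocyclic methylene and keeps the C11 oxygen as a ketone. Enone 35 is the dehydrogenated form of silyl enol ether 33.

**Rings B and C.** In 33 the bonds C8–C9 and C13–C14 are cut together, giving triene 32. One cycloaddition then makes quaternary C8, C9, the δ-lactone and ring C. The ester tether through O20 forces the diene end C9 onto the acrylate carbon C8, the opposite of the bond an untethered pair would form. The 2-silyloxy group of the diene puts the oxygen on C11.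

**Triene assembly.** Triene 32 is the enol silyl ether of ester 31, which is cut at O20–C7 into alcohol 26 and acid 30. The vinyl ketone arm of 26 is grown from the C9 aldehyde 21 by one carbon (C11, aldehyde 23) and then two (C12, C13; alcohol 24, ketone 25). O20 stays silylated (19 to 25) because these steps use ylide and Grignard reagents. Acid 30 comes from malonate 27 through diacid 28.

**Differentiating the two arms on C10.** Aldehyde 21 goes back through alcohol 20 to silane 19, and 19 through alcohol 18 and acid 17 to ester 16. C20 is reduced and protected while C9 is still a C–Si bond, so the two hydroxymethyl groups on C10 never have to be told apart.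

**Ring A (key disconnection).** In 16 the bond C5–C10 is cut, giving open-chain lactone ester 14 (as its bis-enolate 15). The bond lies between two α-carbons, so the forward step is an oxidation of two enolates, not a polar bond formation. It gives ring A, the cis ring fusion and quaternary C10 in one step from a chain whose only stereocentre is C4. The C20 carbonyl is carried as a tert-butyl ester and not as an imide for two reasons. α-Branched imides of oxazolidinones resist deprotonation because of allylic 1,3-strain in the fully substituted enolate. A neopentyl imide next to the lactone could also not be reduced cleanly afterwards. The ester enolises readily, does not acylate the lactone enolate, and is later reduced by way of acid 17.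

**Chain C1–C10.** Ester 14 comes from enoate 13 by hydrogenation, and 13 is cut at C1=C10 into aldehyde 12 and phosphonate 4. The silylmethyl group (future C9) arrives on the phosphonate, made from 3 and iodide 2 (from chloride 1). No enolate therefore has to be alkylated beside the lactone.

**C4.** Aldehyde 12 comes from hydroxy lactone 11, and 11 from silyl enol ether 9 by cleavage of both C=C bonds. Ether 9 derives from ketone 8, made by enantioselective conjugate addition of the alkenyl group of 5 to enone 6. The six ring carbons of 6 end as C6, C5, C4, C3, C2 and C1. The alkenyl carbon on C4 ends as C19.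

## Alternatives that were turned down

**Alternative 1:** The disconnection is C15–C16, the last bond of ring D. Forward, CrCl2 with catalytic NiCl2 would turn a 1-iodovinyl group on C13 into a vinylchromium reagent. This adds to a C15 aldehyde on C8 and closes the five-membered ring, giving the C11 silyl ether of the target, A1.

- For: the C15 carbinol and the exocyclic methylene arise in the ring-closing step, organochromium reagents leave both lactones alone, and no redox changes are needed at C15. On this point it is stronger than the chosen route, which spends three steps on C15.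
- Against: it solves ring D only. Rings A, B and C, both quaternary carbons C8 and C10, and C11 must already exist, so the hard bonds C5–C10 and C8–C9 are left to unstated chemistry.
- Against: the substrate carries a formyl group and the lactone carbonyl on the same quaternary C8, a 1,3-dicarbonyl without α-hydrogen that is open to deformylation.
- Against: the C15 configuration is fixed by the aldehyde face that the rigid closure exposes. If that is the wrong one, the same oxidation and reduction are needed anyway.
- In its place the chosen strategy puts its key step on the skeleton: ring A and spiro C10 come from an open chain, and the two arms on C10 are differentiated from the outset.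

**Alternative 2:** The disconnection is C8–C9 with loss of the O–C12 bond. Forward, the silyl ketene acetal of a δ-lactone (C7, O, C12, C13, C14, C8) with an (E)-alkenyl group (C11=C9–C10) on C12 would undergo an Ireland–Claisen shift. The lactone contracts to carbocyclic ring C, giving the cyclohexenecarboxylic acid A2.

- For: quaternary C8 and C9 are set together in one ordered, ring-constrained transition state, with chirality passed on from C12. For the C8/C9 relation this is stronger than the Diels–Alder step of the chosen route, which depends on an endo/exo preference.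
- Against: the new bond joins a fully substituted ketene acetal carbon to an alkene carbon that bears quaternary C10, which is a very crowded [3,3] shift.
- Against: the lactone enolate has the C15 ether oxygen in the β-position and can eliminate it.
- Against: the configuration of C9 relative to C10 lies outside the pericyclic array and is left to rotamer preference.
- Against: A2 has a C11=C12 alkene where the target needs a C11 alcohol, so a regio- and stereoselective hydration follows. Ring B and ring D are still open.
- The chosen route brings the C11 oxygen in with the diene, closes ring B in the same step as ring C, and makes C10 in its key step and not before it.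

**Alternative 3:** The disconnection is C8–C9 and C12–C13. Forward, NaOCH2CF3 would convert a chloromethyl ketone (C9, C11, C12) into an oxyallyl cation. This adds across C8 and C13 of a cyclopentadiene-1-carboxylate ester tethered through O20, giving the lactone-fused bicyclo[3.2.1]octenone A3.

- For: one step closes ring B and the whole bicycle, makes quaternary C8 and delivers the C11 ketone. In rings per step it is clearly stronger than the chosen route, which needs a cycloaddition and a radical cyclisation.
- Against: cyclopentadienyl esters equilibrate by 1,5-hydrogen shifts and dimerise, so the required 1-carboxylate isomer is not secured.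
- Against: the diene is electron-poor at the terminus that must bond to an electrophilic oxyallyl cation, and Favorskii rearrangement of the chloroketone competes.
- Against: the C9 configuration follows the compact or extended mode, and the facial relation to C10 has no evident control.
- Against: A3 lacks C17 and the C15 oxygen. Its C15=C16 alkene must be turned regioselectively into a 15-ol and a 16-methylene.
- The chosen strategy gives up this convergence for steps of known type whose selectivity can be reasoned from the substrate. Like the other two alternatives, alternative 3 presupposes ring A with C10, which is what the chosen key step makes.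

Key step: step 9

Remark: the sense of induction of the chiral ligand in step 3 is not assumed; the antipode is used that gives (R)-8.

Remark: C10 of 14 is stereogenic but becomes planar in step 9, so 14 is carried as both epimers.

## Route

Step 1
Reactants: 1 (chloromethyl)dimethyl(phenyl)silane
Product: 2 (iodomethyl)dimethyl(phenyl)silane
Conditions: NaI, acetone, reflux
Reagents that add atoms: sodium iodide, [Na+].[I-]
Why: Finkelstein exchange driven by precipitation of NaCl; the iodide is the better SN2 partner for step 2.

Step 2
Reactants: 3 tert-butyl 2-(diethoxyphosphoryl)acetate; 2 (iodomethyl)dimethyl(phenyl)silane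
Product: 4 tert-butyl 2-(diethoxyphosphoryl)-3-[dimethyl(phenyl)silyl]propanoate (racemic)
Conditions: NaH, DMF, 0 °C; then 2, 50 °C
Reagents that add atoms: none
Why: C-alkylation of a stabilised phosphonoacetate anion with a primary iodide activated by the α-silicon; a second alkylation is held back by the bulk of the silylmethyl group.

Step 3
Reactants: 5 hex-1-yne; 6 3-methylcyclohex-2-en-1-one
Product: 8 (3R)-3-[(1E)-hex-1-en-1-yl]-3-methylcyclohexan-1-one, via alkenylalane 7 (not isolated)
Conditions: 5, (iBu)2AlH, heptane, 50 °C; then 6, copper thiophene-2-carboxylate Cu(O2CC4H3S) (10 mol%), chiral phosphinamine Ph2P–N[CH(CH3)Ph]2 (11 mol%), Et2O, −30 °C; aq HCl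
Reagents that add atoms: none
Why: syn-hydroalumination gives the (E)-alkenylalane, and its alkenyl group is delivered in a copper-catalysed enantioselective conjugate addition to the β-methyl enone. The chiral copper–ligand complex selects the enone face and so sets quaternary C4; the alkenyl carbon is the future C19.

Step 4
Reactants: 8 (3R)-3-[(1E)-hex-1-en-1-yl]-3-methylcyclohexan-1-one
Product: 9 {[(5R)-5-[(1E)-hex-1-en-1-yl]-5-methylcyclohex-1-en-1-yl]oxy}trimethylsilane
Conditions: LiN(iPr)2, Me3SiCl, THF, −78 °C
Reagents that add atoms: chlorotrimethylsilane, C[Si](C)(C)Cl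
Why: kinetic enolisation with in-situ silylation takes the proton from the CH2 remote from the quaternary carbon, since the other α-CH2 is shielded by it. This places the enol double bond where the ring is to be cut.

Step 5
Reactants: 9 {[(5R)-5-[(1E)-hex-1-en-1-yl]-5-methylcyclohex-1-en-1-yl]oxy}trimethylsilane
Product: 11 (4R)-4-(3-hydroxypropyl)-4-methyloxolan-2-one, via dihydroxy acid 10 (not isolated)
Conditions: O3, CH2Cl2/MeOH, −78 °C; NaBH4, −78 °C to rt; 2 M HCl
Reagents that add atoms: ozone, [O-][O+]=O
Why: ozonolysis cleaves both the silyl enol ether (to the C6 acid and the C1 aldehyde) and the alkenyl group (to the C19 aldehyde); borohydride work-up reduces the aldehydes. On acidification the γ-hydroxy acid closes to the five-membered lactone in preference to the seven-membered one; C4 is untouched.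

Step 6
Reactants: 11 (4R)-4-(3-hydroxypropyl)-4-methyloxolan-2-one
Product: 12 3-[(3R)-3-methyl-5-oxooxolan-3-yl]propanal
Conditions: TEMPO (10 mol%), PhI(OAc)2, CH2Cl2, rt
Reagents that add atoms: none
Why: oxoammonium-mediated oxidation of a primary alcohol stops at the aldehyde and leaves the lactone alone.

Step 7
Reactants: 12 3-[(3R)-3-methyl-5-oxooxolan-3-yl]propanal; 4 tert-butyl 2-(diethoxyphosphoryl)-3-[dimethyl(phenyl)silyl]propanoate
Product: 13 tert-butyl 2-{[dimethyl(phenyl)silyl]methyl}-5-[(3R)-3-methyl-5-oxooxolan-3-yl]pent-2-enoate (E/Z mixture)
Conditions: NaH, THF, 0 °C; then 12, 0 °C to rt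
Reagents that add atoms: none
Why: Horner–Wadsworth–Emmons olefination joins C1 to C10 and brings in C20 (ester) and C9 (silylmethyl) at once; the stabilised anion does not attack the lactone. The alkene geometry is irrelevant because the bond is hydrogenated next.

Step 8
Reactants: 13 tert-butyl 2-{[dimethyl(phenyl)silyl]methyl}-5-[(3R)-3-methyl-5-oxooxolan-3-yl]pent-2-enoate
Product: 14 tert-butyl 2-{[dimethyl(phenyl)silyl]methyl}-5-[(3R)-3-methyl-5-oxooxolan-3-yl]pentanoate (both epimers at C10)
Conditions: H2 (1 atm), Pd/C, EtOAc, rt
Reagents that add atoms: none
Why: catalytic hydrogenation of the conjugated trisubstituted alkene; the aryl–silicon bond, the tert-butyl ester and the lactone are inert under these conditions.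

Step 9
Reactants: 14 tert-butyl 2-{[dimethyl(phenyl)silyl]methyl}-5-[(3R)-3-methyl-5-oxooxolan-3-yl]pentanoate
Product: 16 tert-butyl (3aR,7R,7aR)-7-{[dimethyl(phenyl)silyl]methyl}-3a-methyl-1-oxooctahydro-2-benzofuran-7-carboxylate, via dilithium bis-enolate 15 (not isolated)
Conditions: LiN(iPr)2 (2.3 equiv), THF, −78 °C; Fe(acac)3 (2.2 equiv), −78 °C to rt, 0.02 M
Reagents that add atoms: none
Why: Two equivalents of base give the lithium enolates of the lactone (C5) and of the α-branched ester (C10); Fe(acac)3 removes one electron from an iron-bound enolate, most easily the more substituted ester enolate, the α-carbonyl radical at C10 is captured by the neighbouring lactone enolate, and a second trivalent iron takes the second electron to leave the 1,4-dicarbonyl C6–C5–C10–C20. The closest known reaction type is the intramolecular oxidative coupling of ester, lactone and amide dienolates with trivalent iron or divalent copper salts. Ring A closes as a six-membered ring, 6-exo with respect to the lactone enolate C5=C6. At C5 the three-carbon tether from C4 can reach only the face of the planar lactone enolate that carries C3, so the γ-lactone must end cis-fused. At C10 a chair-like transition state keeps the bulky silylmethyl group equatorial and lets one metal bridge the two enolate oxygens, which puts C20 axial and cis to C6; the other arrangement would set the silylmethyl group 1,3-diaxial to C19. The step needs ring closure to win over dimerisation, which dilution and the ring size secure, and it needs no acyl transfer between the two sites, which full double enolisation and the unreactive tert-butyl ester secure. Fe(acac)3 is chosen over divalent copper because further oxidation of the C10 radical to a β-silyl cation would end in loss of silicon. The C10 configuration of 14 is erased on enolisation, so the epimer mixture is used as such.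

Step 10
Reactants: 16 tert-butyl (3aR,7R,7aR)-7-{[dimethyl(phenyl)silyl]methyl}-3a-methyl-1-oxooctahydro-2-benzofuran-7-carboxylate
Product: 17 carboxylic acid of 16 (CO2H on C10, cis to C6)
Conditions: CF3CO2H, CH2Cl2, 0 °C to rt
Reagents that add atoms: none
Why: acidolysis of the tert-butyl ester through the tert-butyl cation; the lactone is stable, and the short, cold exposure is meant to spare the phenyl–silicon bond.

Step 11
Reactants: 17 carboxylic acid of 16
Product: 18 C20 alcohol (hydroxymethyl on C10 cis to C6; silylmethyl trans)
Conditions: BH3·SMe2, THF, 0 °C to rt; MeOH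
Reagents that add atoms: none
Why: borane reduces a carboxylic acid through its acyloxyborane far faster than a lactone, so C20 alone is reduced. No alkoxide is formed, which avoids migration of the γ-lactone from O19 to O20.

Step 12
Reactants: 18 C20 alcohol
Product: 19 C20 triisopropylsilyl ether
Conditions: iPr3SiOTf, 2,6-lutidine, CH2Cl2, 0 °C
Reagents that add atoms: triisopropylsilyl trifluoromethanesulfonate, CC(C)[Si](C(C)C)(C(C)C)OS(=O)(=O)C(F)(F)F
Why: silylation of the neopentyl primary alcohol with a silyl triflate under non-nucleophilic base; the group has no aryl–silicon bond and withstands the peracid, ylide, acid and Grignard steps that follow.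

Step 13
Reactants: 19 C20 triisopropylsilyl ether
Product: 20 C9 alcohol (hydroxymethyl on C10 trans to C6)
Conditions: KBr, CH3CO3H, NaOAc, AcOH, rt
Reagents that add atoms: peracetic acid, CC(=O)OO
Why: Fleming–Tamao oxidation: ipso-bromodesilylation of the phenyl group, then peracid-induced 1,2-shift of C9 from silicon to oxygen with retention. The buffered acidic medium leaves the lactone and the silyl ether intact.

Step 14
Reactants: 20 C9 alcohol
Product: 21 C9 aldehyde
Conditions: Dess–Martin periodinane, NaHCO3, CH2Cl2, rt
Reagents that add atoms: none
Why: periodinane oxidation of a hindered primary alcohol under neutral conditions; the aldehyde sits on quaternary C10 and cannot enolise.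

Step 15
Reactants: 21 C9 aldehyde
Product: 23 homologous aldehyde (C10–C9H2–C11HO), via methyl enol ether 22 (not isolated)
Conditions: [Ph3PCH2OMe]Cl, KN(SiMe3)2, THF, 0 °C; then 1 M HCl, THF, rt
Reagents that add atoms: (methoxymethyl)triphenylphosphonium chloride, [Cl-].COC[P+](c1ccccc1)(c1ccccc1)c1ccccc1; water, O
Why: Wittig methoxymethylenation with a small, reactive ylide adds C11 to the neopentyl aldehyde, and mild acid hydrolysis of the enol ether releases the aldehyde.

Step 16
Reactants: 23 homologous aldehyde
Product: 24 allylic alcohol (C11 carbinol, both epimers)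
Conditions: CH2=CHMgBr, THF, −78 °C
Reagents that add atoms: vinylmagnesium bromide, C=C[Mg]Br
Why: Grignard addition to the aldehyde at low temperature, where the lactone is not attacked; the C11 configuration is lost in the next step.

Step 17
Reactants: 24 allylic alcohol
Product: 25 vinyl ketone (C9H2–C11(=O)–C12H=C13H2)
Conditions: Dess–Martin periodinane, NaHCO3, CH2Cl2, 0 °C
Reagents that add atoms: none
Why: neutral oxidation of the secondary allylic alcohol to the enone without base that could polymerise it.

Step 18
Reactants: 25 vinyl ketone
Product: 26 hydroxy vinyl ketone (free C20 alcohol)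
Conditions: HF·pyridine, THF/pyridine, 0 °C to rt
Reagents that add atoms: none
Why: acidic fluoride cleaves the silyl ether without ever forming the C20 alkoxide, which avoids both lactone migration and conjugate addition to the enone.

Step 19
Reactants: 27 dimethyl 2-(prop-2-yn-1-yl)propanedioate
Product: 28 2-(prop-2-yn-1-yl)propanedioic acid
Conditions: KOH, MeOH/H2O, rt; HCl
Reagents that add atoms: potassium hydroxide, [K+].[OH-]
Why: saponification of both esters; the terminal alkyne is inert.

Step 20
Reactants: 28 2-(prop-2-yn-1-yl)propanedioic acid
Product: 30 2-methylidenepent-4-ynoic acid, via Mannich base 29 (not isolated)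
Conditions: (CH2O)n, Et2NH, EtOAc, reflux
Reagents that add atoms: formaldehyde (as paraformaldehyde), C=O
Why: Mannich reaction at the malonic carbon followed by decarboxylative loss of the amine, the standard way from a monoalkylmalonic acid to the 2-alkylacrylic acid.

Step 21
Reactants: 26 hydroxy vinyl ketone; 30 2-methylidenepent-4-ynoic acid
Product: 31 C20 ester of 26 with 30 (acrylate dienophile on O20)
Conditions: DCC, DMAP (cat.), CH2Cl2, 0 °C to rt
Reagents that add atoms: none
Why: Steglich esterification of the primary neopentyl alcohol under nearly neutral conditions; it installs C7, C8, C14 and the propargyl unit C15–C17.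

Step 22
Reactants: 31 C20 ester
Product: 32 (Z)-silyl dienol ether (C9=C11(OSitBuMe2)–C12=C13)
Conditions: tBuMe2SiOTf, Et3N, CH2Cl2, −78 to 0 °C
Reagents that add atoms: tert-butyldimethylsilyl trifluoromethanesulfonate, CC(C)(C)[Si](C)(C)OS(=O)(=O)C(F)(F)F
Why: soft enolisation silylates the ketone at its only enolisable position C9 and leaves the ester and the lactone alone; the enol ether forms with O cis to C10, which is the diene geometry with C10 on the outside.

Step 23
Reactants: 32 (Z)-silyl dienol ether
Product: 33 tetracyclic silyl enol ether (δ-lactone cis-fused to ring C; C11(OSi)=C12; prop-2-ynyl on C8 cis to H9)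
Conditions: PhMe (0.01 M), 2,6-di-tert-butyl-4-methylphenol, 170 °C, sealed tube
Reagents that add atoms: none
Why: thermal intramolecular Diels–Alder reaction forms C9–C8 and C13–C14, closing the δ-lactone and ring C and creating quaternary C8 and C9; the fully substituted C10 in the tether favours the reactive rotamer and offers no hydrogen for a 1,5-shift of the diene. With the ester carbonyl C7 under the diene (endo) the lactone is cis-fused to ring C and the propargyl arm ends cis to H9. The silyloxy group on C11, cis to C10, is expected to turn toward the C1 methylene and away from C5 with its lactone, so the dienophile adds on the C5/C20 side and C11 ends syn to C1.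

Step 24
Reactants: 33 tetracyclic silyl enol ether
Product: 35 enone (C11 ketone, C12=C13), via C12 selenide 34 (not isolated)
Conditions: PhSeCl, CH2Cl2, −78 °C; then H2O2, pyridine, 0 °C to rt
Reagents that add atoms: none
Why: selenenylation of the silyl enol ether at C12, then selenoxide syn-elimination, which can only run toward C13. This route avoids divalent palladium, which could add the enol ether across the alkyne.

Step 25
Reactants: 35 enone
Product: 37 pentacyclic ketone (11-oxo, 16-methylene, C15 as CH2), via vinylstannane 36 (not isolated)
Conditions: Bu3SnH, AIBN, PhH, 80 °C, slow addition; then HCl, Et2O/CH2Cl2, 0 °C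
Reagents that add atoms: none
Why: the stannyl radical adds to the terminal alkyne carbon C17, and the C16 vinyl radical closes 5-exo onto the enone β-carbon C13 (radical conjugate addition); protodestannylation then leaves the methylene group. C13 has only one possible configuration because the new bridge spans C8 and C13 on one face of ring C.

Step 26
Reactants: 37 pentacyclic ketone
Product: 38 15-hydroxy-11-ketone (C15 epimers; hydroxyl on the face away from C9 expected to prevail)
Conditions: SeO2 (0.5 equiv), tBuOOH, CH2Cl2, rt
Reagents that add atoms: tert-butyl hydroperoxide, CC(C)(C)OO; selenium dioxide, O=[Se]=O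
Why: allylic oxidation by ene reaction and [2,3]-shift; C15 is the only allylic CH2 because C13 is a bridgehead. Oxygen is delivered on the open face of the bridge, so the wrong C15 epimer should prevail and is corrected in steps 27 and 28.

Step 27
Reactants: 38 15-hydroxy-11-ketone
Product: 39 11,15-dione (16-methylene-15-ketone)
Conditions: Dess–Martin periodinane, NaHCO3, CH2Cl2, rt
Reagents that add atoms: none
Why: neutral oxidation converges both C15 epimers (and any enone already present) on one methylene ketone; H9 is not at risk because an enol toward C9 would lie between two quaternary carbons.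

Step 28
Reactants: 39 11,15-dione
Product: 40 guidongnin
Conditions: NaBH4, CeCl3·7H2O, MeOH, −78 to −20 °C
Reagents that add atoms: none
Why: Luche reduction gives 1,2-addition at the methylene ketone from the face remote from the C9–C11–C12 bridge, leaving the C15 hydroxyl turned toward that bridge. At C11 the face next to the axial C10 substituent on C9 is closed, so hydride should enter from the side of the C15–C16 bridge and give the equatorial alcohol cis to C10; the lactones are not reduced.

## Compound list

1 | (chloromethyl)dimethyl(phenyl)silane | ClC[Si](C)(C)c1ccccc1 | starting material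
2 | (iodomethyl)dimethyl(phenyl)silane | IC[Si](C)(C)c1ccccc1 | intermediate
3 | tert-butyl 2-(diethoxyphosphoryl)acetate | CCOP(=O)(OCC)CC(=O)OC(C)(C)C | starting material
4 | tert-butyl 2-(diethoxyphosphoryl)-3-[dimethyl(phenyl)silyl]propanoate (racemic) | CCOP(=O)(OCC)C(C[Si](C)(C)c1ccccc1)C(=O)OC(C)(C)C | intermediate
5 | hex-1-yne | CCCCC#C | starting material
6 | 3-methylcyclohex-2-en-1-one | CC1=CC(=O)CCC1 | starting material
7 | [(1E)-hex-1-en-1-yl]bis(2-methylpropyl)alumane | CCCC/C=C/[Al](CC(C)C)CC(C)C | intermediate
8 | (3R)-3-[(1E)-hex-1-en-1-yl]-3-methylcyclohexan-1-one | O=C1CCC[C@@](C)(/C=C/CCCC)C1 | intermediate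
9 | {[(5R)-5-[(1E)-hex-1-en-1-yl]-5-methylcyclohex-1-en-1-yl]oxy}trimethylsilane | C[Si](C)(C)OC1=CCC[C@@](C)(/C=C/CCCC)C1 | intermediate
10 | (3R)-6-hydroxy-3-(hydroxymethyl)-3-methylhexanoic acid | OCCC[C@@](C)(CO)CC(=O)O | intermediate
11 | (4R)-4-(3-hydroxypropyl)-4-methyloxolan-2-one | OCCC[C@@]1(C)COC(=O)C1 | intermediate
12 | 3-[(3R)-3-methyl-5-oxooxolan-3-yl]propanal | O=CCC[C@@]1(C)COC(=O)C1 | intermediate
13 | tert-butyl 2-{[dimethyl(phenyl)silyl]methyl}-5-[(3R)-3-methyl-5-oxooxolan-3-yl]pent-2-enoate (E/Z mixture) | CC(C)(C)OC(=O)C(C[Si](C)(C)c1ccccc1)=CCC[C@@]2(C)COC(=O)C2 | intermediate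
14 | tert-butyl 2-{[dimethyl(phenyl)silyl]methyl}-5-[(3R)-3-methyl-5-oxooxolan-3-yl]pentanoate (both C10 epimers) | CC(C)(C)OC(=O)C(CCC[C@@]1(C)COC(=O)C1)C[Si](C)(C)c2ccccc2 | intermediate
15 | dilithium bis-enolate of 14 (lactone enolate C5=C6, ester enolate C10=C20) | [Li+].[Li+].CC(C)(C)OC([O-])=C(CCC[C@@]1(C)COC([O-])=C1)C[Si](C)(C)c2ccccc2 | intermediate
16 | tert-butyl (3aR,7R,7aR)-7-{[dimethyl(phenyl)silyl]methyl}-3a-methyl-1-oxooctahydro-2-benzofuran-7-carboxylate (ring A closed; C19, C6, C20 on one face) | CC(C)(C)OC(=O)[C@]1(CCC[C@@]2(C)COC(=O)[C@H]21)C[Si](C)(C)c3ccccc3 | intermediate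
17 | carboxylic acid of 16 (CO2H on C10 cis to C6) | OC(=O)[C@]1(CCC[C@@]2(C)COC(=O)[C@H]21)C[Si](C)(C)c3ccccc3 | intermediate
18 | C20 alcohol: ring-A lactone with CH2OH (cis to C6) and CH2SiMe2Ph on C10 | OC[C@]1(CCC[C@@]2(C)COC(=O)[C@H]21)C[Si](C)(C)c3ccccc3 | intermediate
19 | C20 triisopropylsilyl ether of 18 | CC(C)[Si](C(C)C)(C(C)C)OC[C@]1(CCC[C@@]2(C)COC(=O)[C@H]21)C[Si](C)(C)c3ccccc3 | intermediate
20 | C9 alcohol: ring-A lactone with CH2OSi(iPr)3 (C20) and CH2OH (C9) on C10 | CC(C)[Si](C(C)C)(C(C)C)OC[C@]1(CCC[C@@]2(C)COC(=O)[C@H]21)CO | intermediate
21 | C9 aldehyde | CC(C)[Si](C(C)C)(C(C)C)OC[C@]1(CCC[C@@]2(C)COC(=O)[C@H]21)C=O | intermediate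
22 | methyl enol ether C9H=C11H–OMe (E/Z mixture) | CC(C)[Si](C(C)C)(C(C)C)OC[C@]1(CCC[C@@]2(C)COC(=O)[C@H]21)C=COC | intermediate
23 | homologous aldehyde C9H2–C11HO | CC(C)[Si](C(C)C)(C(C)C)OC[C@]1(CCC[C@@]2(C)COC(=O)[C@H]21)CC=O | intermediate
24 | allylic alcohol C9H2–C11H(OH)–CH=CH2 (both C11 epimers) | CC(C)[Si](C(C)C)(C(C)C)OC[C@]1(CCC[C@@]2(C)COC(=O)[C@H]21)CC(O)C=C | intermediate
25 | vinyl ketone C9H2–C11(=O)–CH=CH2 with O20 silylated | CC(C)[Si](C(C)C)(C(C)C)OC[C@]1(CCC[C@@]2(C)COC(=O)[C@H]21)CC(=O)C=C | intermediate
26 | hydroxy vinyl ketone (free C20 alcohol) | OC[C@]1(CCC[C@@]2(C)COC(=O)[C@H]21)CC(=O)C=C | intermediate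
27 | dimethyl 2-(prop-2-yn-1-yl)propanedioate | COC(=O)C(CC#C)C(=O)OC | starting material
28 | 2-(prop-2-yn-1-yl)propanedioic acid | OC(=O)C(CC#C)C(=O)O | intermediate
29 | 2-[(diethylamino)methyl]-2-(prop-2-yn-1-yl)propanedioic acid | CCN(CC)CC(CC#C)(C(=O)O)C(=O)O | intermediate
30 | 2-methylidenepent-4-ynoic acid | C=C(CC#C)C(=O)O | intermediate
31 | C20 2-methylidenepent-4-ynoate of 26 | C=C(CC#C)C(=O)OC[C@]1(CCC[C@@]2(C)COC(=O)[C@H]21)CC(=O)C=C | intermediate
32 | (Z)-silyl dienol ether of 31 (C9=C11(OSitBuMe2)–C12=C13) | C=C(CC#C)C(=O)OC[C@]1(CCC[C@@]2(C)COC(=O)[C@H]21)/C=C(\O[Si](C)(C)C(C)(C)C)C=C | intermediate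
33 | tetracyclic silyl enol ether (rings A, B, C and γ-lactone; C11(OSi)=C12; prop-2-ynyl on C8) | C1=C(O[Si](C)(C)C(C)(C)C)[C@H]2[C@@]3(CCC[C@@]4(C)COC(=O)[C@H]43)COC(=O)[C@@]2(CC#C)CC1 | intermediate
34 | C12 phenylselanyl C11 ketone (C12 epimers) | C1([Se]c5ccccc5)C(=O)[C@H]2[C@@]3(CCC[C@@]4(C)COC(=O)[C@H]43)COC(=O)[C@@]2(CC#C)CC1 | intermediate
35 | enone (C11 ketone, C12=C13; prop-2-ynyl on C8) | C1=CC(=O)[C@H]2[C@@]3(CCC[C@@]4(C)COC(=O)[C@H]43)COC(=O)[C@@]2(CC#C)C1 | intermediate
36 | C17 tributylstannyl derivative of 37 (E/Z mixture) | CCCC[Sn](CCCC)(CCCC)C=C1[C@@H]2CC(=O)[C@H]3[C@@]4(CCC[C@@]5(C)COC(=O)[C@H]54)COC(=O)[C@]3(C2)C1 | intermediate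
37 | 11-oxo-15-deoxy pentacycle (16-methylene) | C=C1[C@@H]2CC(=O)[C@H]3[C@@]4(CCC[C@@]5(C)COC(=O)[C@H]54)COC(=O)[C@]3(C2)C1 | intermediate
38 | 15-hydroxy-11-oxo pentacycle (C15 epimers) | C=C1[C@@H]2CC(=O)[C@H]3[C@@]4(CCC[C@@]5(C)COC(=O)[C@H]54)COC(=O)[C@]3(C2)C1O | intermediate
39 | 11,15-dioxo pentacycle (16-methylene) | C=C1[C@@H]2CC(=O)[C@H]3[C@@]4(CCC[C@@]5(C)COC(=O)[C@H]54)COC(=O)[C@]3(C2)C1=O | intermediate
40 | guidongnin | C=C1[C@@H]2C[C@@H](O)[C@H]3[C@@]4(CCC[C@@]5(C)COC(=O)[C@H]54)COC(=O)[C@]3(C2)[C@@H]1O | target

## Step count and risks

Total step count: 28. Longest linear sequence: 24 steps (steps 3 to 18 and 21 to 28); steps 1, 2 and 19, 20 are side branches.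

**Step 9 (key step).**
- What may go wrong: the second deprotonation, at the α-branched ester, may be incomplete, so the mono-enolate is simply reprotonated or attacks the other carbonyl; coupling between two molecules may compete with ring closure; the C10 radical may be oxidised further and lose silicon; the bond may form on the other face of the C10 enolate.
- Fallback: separate enolisation from oxidation. Compound 14 is treated with LiN(iPr)2 and Me3SiCl to give the bis(trimethylsilyl ketene acetal) F1, which is isolated. F1 is then coupled with TiCl4 in CH2Cl2 (oxidative coupling of ketene silyl acetals, tetravalent titanium going to trivalent), returning to the route at 16. No amine, no lithium aggregates and no proton source are present in the bond-forming step.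

**Step 23.**
- What may go wrong: the cycloaddition may be slow, because the ester must reach its s-cis form and the diene polarisation opposes the regiochemistry that the tether imposes. Desilylation or polymerisation then competes. Closure may also run through the exo tether or on the other diene face, giving the trans-fused or the C8/C9-epimeric adduct.
- Fallback: use an unpolarised diene and bring in the C11 oxygen afterwards. Aldehyde 21 is olefinated with allylidenetriphenylphosphorane and isomerised with a trace of iodine to the (E)-butadiene F2. HF·pyridine gives alcohol F3, and esterification with 30 (DCC, DMAP) gives triene F4. Thermolysis gives the cyclohexene adduct F5 (C11=C12), and peracid gives epoxide F6. Phenylselenide anion opens F6 at the less hindered C12 to the hydroxy selenide F7, and H2O2 eliminates toward C13 to give the allylic alcohol F8. Dess–Martin oxidation of F8 returns to the route at 35.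

**Step 25.**
- What may go wrong: the stannyl radical may add to the alkyne without ring closure (plain hydrostannation), or the enone may be reduced, if ring C does not readily place the propargyl arm axial.
- Fallback: make the vinyl metal directly. Compound 35 is treated with B-bromo-9-borabicyclo[3.3.1]nonane and then AcOH to give the 2-bromoallyl compound F9. F9 is cyclised by reductive Heck reaction (Pd(OAc)2, PPh3, HCO2Na, Bu4NCl, DMF; zerovalent palladium inserts into C–Br, adds to C13, and formate supplies the hydride), returning to the route at 37.

**Step 28.**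
- What may go wrong: hydride may enter C11 from the side of C10 and give the axial alcohol, or conjugate reduction of the methylene ketone may intrude. Two centres are set in one flask.
- Fallback: set the two carbinols separately. Compound 37 is reduced at C11 alone (NaBH4, or SmI2 in THF/iPrOH for the thermodynamically preferred equatorial alcohol) to give F10. SeO2/tBuOOH gives the diol F11. MnO2 oxidises only the allylic C15 alcohol to the hydroxy enone F12. Luche reduction of F12 returns to the route at 40.

## Further compounds

F1 | step 9 | bis(trimethylsilyl ketene acetal) of 14 | CC(C)(C)OC(O[Si](C)(C)C)=C(CCC[C@@]1(C)COC(O[Si](C)(C)C)=C1)C[Si](C)(C)c2ccccc2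
F2 | step 23 | (E)-buta-1,3-dienyl compound with O20 silylated | CC(C)[Si](C(C)C)(C(C)C)OC[C@]1(CCC[C@@]2(C)COC(=O)[C@H]21)/C=C/C=C
F3 | step 23 | (E)-buta-1,3-dienyl C20 alcohol | OC[C@]1(CCC[C@@]2(C)COC(=O)[C@H]21)/C=C/C=C
F4 | step 23 | C20 2-methylidenepent-4-ynoate of F3 | C=C(CC#C)C(=O)OC[C@]1(CCC[C@@]2(C)COC(=O)[C@H]21)/C=C/C=C
F5 | step 23 | tetracyclic cyclohexene adduct (C11=C12) | C1=C[C@H]2[C@@]3(CCC[C@@]4(C)COC(=O)[C@H]43)COC(=O)[C@@]2(CC#C)CC1
F6 | step 23 | C11,C12 epoxide of F5 (either face) | C12OC1[C@H]3[C@@]4(CCC[C@@]5(C)COC(=O)[C@H]54)COC(=O)[C@@]3(CC#C)CC2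
F7 | step 23 | C11 hydroxy C12 phenylselanyl compound | C1([Se]c6ccccc6)C(O)[C@H]2[C@@]3(CCC[C@@]4(C)COC(=O)[C@H]43)COC(=O)[C@@]2(CC#C)CC1
F8 | step 23 | allylic alcohol (C11 hydroxyl, C12=C13) | C1=CC(O)[C@H]2[C@@]3(CCC[C@@]4(C)COC(=O)[C@H]43)COC(=O)[C@@]2(CC#C)C1
F9 | step 25 | 2-bromoprop-2-enyl analogue of 35 | C1=CC(=O)[C@H]2[C@@]3(CCC[C@@]4(C)COC(=O)[C@H]43)COC(=O)[C@@]2(CC(Br)=C)C1
F10 | step 28 | 11-hydroxy-15-deoxy pentacycle (C11 as in the target) | C=C1[C@@H]2C[C@@H](O)[C@H]3[C@@]4(CCC[C@@]5(C)COC(=O)[C@H]54)COC(=O)[C@]3(C2)C1
F11 | step 28 | 11,15-diol (C15 epimers) | C=C1[C@@H]2C[C@@H](O)[C@H]3[C@@]4(CCC[C@@]5(C)COC(=O)[C@H]54)COC(=O)[C@]3(C2)C1O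
F12 | step 28 | 11-hydroxy-15-oxo pentacycle | C=C1[C@@H]2C[C@@H](O)[C@H]3[C@@]4(CCC[C@@]5(C)COC(=O)[C@H]54)COC(=O)[C@]3(C2)C1=O
A1 | alternative 1 | guidongnin 11-O-tert-butyldimethylsilyl ether | C=C1[C@@H]2C[C@@H](O[Si](C)(C)C(C)(C)C)[C@H]3[C@@]4(CCC[C@@]5(C)COC(=O)[C@H]54)COC(=O)[C@]3(C2)[C@@H]1O
A2 | alternative 2 | ring-C cyclohex-3-enecarboxylic acid with quaternary C8 | C[Si](C)(C)C#C[C@@H]2C=C[C@@H]([C@@]4(CCC[C@@]5(C)COC(=O)[C@H]54)CO[Si](C)(C)C(C)(C)C)[C@](C(=O)O)(COCc6ccc(OC)cc6)C2
A3 | alternative 3 | lactone-fused bicyclo[3.2.1]oct-6-en-3-one | C1=C[C@@H]2CC(=O)[C@H]3[C@@]4(CCC[C@@]5(C)COC(=O)[C@H]54)COC(=O)[C@]13C2
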